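The rate constants are invented; the result is computed.

Of the 20 mM of starting material in each flask, the protic impurity can destroy up to 20.0%, and the recipes differ in how much of that they allow.

| setting | zeta | gamma | eta | beta |
|---|---|---|---|---|
| starting material | 20 mM (fed, over 30 s) | 20 mM | 20 mM | 20 mM |
| reagent | 40.0 mM | 40.0 mM (fed, over 30 s) | 40.0 mM (in portions, 5, over 30 s) | 40.0 mM |
| protic impurity | 4.00 mM | 4.00 mM | 4.00 mM | 4.00 mM |
| free catalyst | 28 µM | 28 µM | 28 µM | 28 µM |
| time | 2.5 min | 2.5 min | 2.5 min | 2.5 min |
| remark | all else is in the flask from the start; the feed brings no volume worth counting | all else is in the flask from the start; the feed brings no volume worth counting | first portion at the start, last at 30 s | everything together at the start |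

    starting material + free catalyst → catalyst intermediate A (k1 = 48000 M⁻¹ s⁻¹)
    catalyst intermediate C → by-product + catalyst intermediate D (k2 = 530 s⁻¹)
    reagent + catalyst intermediate A → catalyst intermediate B (k3 = 1200 M⁻¹ s⁻¹)
    by-product + catalyst intermediate C → spent catalyst (k4 = 12 M⁻¹ s⁻¹)
    catalyst intermediate B → catalyst intermediate C (k5 = 120 s⁻¹)
    starting material + protic impurity → quenched substrate (k6 = 7.6 M⁻¹ s⁻¹)
    catalyst intermediate D → free catalyst + product (k7 = 45 s⁻¹)

1. the best flask by amount of product, in percent of the starting material charged; "all alike" if 1.5 percentage points covers them all (zeta / gamma / eta / beta / all alike)
2. amount of product at the end, in percent of the starting material charged, zeta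
3. amount of product at the end, in percent of the starting material charged, gamma
4. amount of product at the end, in percent of the starting material charged, eta
5. amount of product at the end, in percent of the starting material charged, beta

At first the impurity looks harmless. In beta, the half-life of starting material is 0.52 s by capture on free catalyst and 22.8 s by the impurity, each step taken by itself with its partner held at its charge. Yet I reckoned the quench at the start of beta at 0.608 mM s⁻¹.

The half-life measures capture, not completion. Once bound, the catalyst must finish its round, so I added the average waits of the other steps, taking the reagent step as pseudo-first-order at the charged reagent. One round takes 0.0533 s, and capture adds 0.00104 s. The catalyst charge divided by that round time is the ceiling, the greatest rate at which intact catalyst can make product at the charged reagent: 0.526 mM s⁻¹. That ceiling is slower than the quench at the start of beta.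

At that ceiling, the charge takes 38.1 s to clear. In beta I let the level fall in a straight line from 20 mM, ignoring what the quench removes, so the average level is half the charge, and I reckoned that 5.55% of the impurity survives. That reckons a loss of 18.9% of the starting material.

In zeta the feed of 0.667 mM s⁻¹ outruns the ceiling, so I reckoned a backlog reaching 4.23 mM when the feed ends. The clearing time is the same, but the peak is this backlog, so I reckoned that 54.2% of the impurity survives and 9.16% of the starting material is lost. I therefore committed to 90.8% product for zeta and 81.1% for beta. In eta the first portion lengthens the reagent wait to 0.104 s, and in gamma the feed starts the reagent from nothing, so I put both flasks near 80.0%, the product left if the whole impurity is used.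

The forecast chose zeta, with 89.5% for zeta, 80.4% for gamma, 80.9% for eta and 81.6% for beta; its zeta figure is lower than mine. Its ground was that “feeding it in keeps its level low and roughly halves that loss”.

The simulation gave zeta as the best flask, with 87.2% for zeta, 80.6% for gamma, 80.6% for eta and 81.8% for beta. Zeta held 12.8% quenched substrate against my 9.16%. A neighbouring flask, zeta with 2.4 mM of protic impurity, has the same ceiling, backlog and clearing time, so the same 54.2% of its impurity should survive, a loss of 5.50%. The simulated neighbour held 8.30% quenched substrate and gave 91.7% product.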